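**Plan**

- Retrosynthesis: in ring A the C4–Br and C6–Br bonds are cut first and the ring is taken back to the cyclohexenone oxidation level. The C3–Br bond is then cut back to a 1,3-dione enol, and last the C2–O aryl ether bond is cut to a diazo dione and a phenol.
- Enabling feature: ring A carries C1–OH, C2–OAr and C3–Br side by side. These are the two carbonyl carbons (C1, C3) and the central carbon (C2) of cyclohexane-1,3-dione, and C4 and C6 are para and ortho to the C1 hydroxyl.
- Forward: cyclohexane-1,3-dione 1 is converted into diazo dione 2. Carbene O–H insertion into 2-bromophenol 3 attaches ring B through oxygen (4), and deoxybromination gives bromo enone 5. Bromine then aromatizes ring A and fills C4 and C6, through bromo enone 6 and phenol 7, to the target 8.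
- No ring is closed at any stage (ring A comes from 1, ring B from 3). The target has no stereocenter, so no stereocontrol is required.

Key step: step 4

Remark: 4 is written as its enol tautomer, the form in which 2-substituted cyclohexane-1,3-diones mainly exist; 6 is racemic and its stereocenter is lost on aromatization.

**Step 1**
Reactants: 1 cyclohexane-1,3-dione
Product: 2 2-diazocyclohexane-1,3-dione
Conditions: 4-acetamidobenzenesulfonyl azide (1.05 equiv), Et3N (1.2 equiv), MeCN, 0 °C → rt
Reagents that add atoms: 4-acetamidobenzenesulfonyl azide, CC(=O)Nc1ccc(cc1)S(=O)(=O)N=[N+]=[N-]
Why: Regitz diazo transfer, in which the triethylammonium enolate of the acidic dione attacks the terminal nitrogen of the sulfonyl azide and the triazene collapses to the diazo dione and the sulfonamide, a standard preparation of this compound.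

**Step 2**
Reactants: 2 2-diazocyclohexane-1,3-dione; 3 2-bromophenol
Product: 4 2-(2-bromophenoxy)-3-hydroxycyclohex-2-en-1-one
Conditions: Rh2(OAc)4 (1 mol %), 3 (3 equiv), PhF, 75 °C, slow addition of 2; NaHCO3 extraction, then acidification
Reagents that add atoms: none
Why: Dirhodium tetraacetate should turn 2 into an electrophilic divalent-rhodium carbenoid with loss of N2, which is trapped at the phenolic oxygen of 3 as an oxonium ylide that collapses by proton transfer (carbenoid O–H insertion, well established for diazo 1,3-dicarbonyl compounds with alcohols and phenols), after which the dione enolizes to 4 and can be separated from excess 3 through its much higher acidity.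

**Step 3**
Reactants: 4 2-(2-bromophenoxy)-3-hydroxycyclohex-2-en-1-one
Product: 5 3-bromo-2-(2-bromophenoxy)cyclohex-2-en-1-one
Conditions: (COBr)2 (1.1 equiv), DMF (1.2 equiv), CH2Cl2, 0 °C; then 4, 0 °C → rt
Reagents that add atoms: oxalyl bromide, O=C(Br)C(Br)=O
Why: Vilsmeier-type deoxybromination of a vinylogous acid, in which the enol oxygen of 4 is activated as an O-iminium ether by the preformed bromoiminium salt and bromide then adds at C3 and expels DMF (addition–elimination), a routine conversion for cyclohexane-1,3-diones that can give only one vinyl bromide here because the dione is symmetric.

**Step 4**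
Reactants: 5 3-bromo-2-(2-bromophenoxy)cyclohex-2-en-1-one
Product: 8 3,4,6-tribromo-2-(2-bromophenoxy)phenol, via 3,6-dibromo-2-(2-bromophenoxy)cyclohex-2-en-1-one 6 (not isolated), via 3-bromo-2-(2-bromophenoxy)phenol 7 (not isolated)
Conditions: Br2 (1.0 equiv), HBr (cat.), AcOH, rt → 70 °C; then Br2 (2.0 equiv), 10 °C → rt
Reagents that add atoms: bromine, BrBr
Why: HBr-catalysed enolization of 5 toward C6 and bromination should give 6, which on warming loses HBr across C5–C6 to a cross-conjugated cyclohexa-2,5-dienone that tautomerizes at once to phenol 7 (bromination at C4 through the extended dienol and loss of HBr across C4–C5 leads to the same phenol, and bromination at the fully substituted C2 is reversible in HBr, so all paths converge). The closest known reaction type is the bromination–dehydrobromination aromatization of cyclohexenones and cyclohexane-1,3-dione derivatives to phenols, followed by ordinary electrophilic bromination of a phenol. No ring is closed and no stereocenter is created; the C6 stereocenter of racemic 6 disappears on aromatization. The step needs site selectivity for C4 and C6 of ring A: in 7 the free hydroxyl directs para (C4) and ortho (C6), the second ortho position C2 is blocked by the aryloxy group and C5 is meta to the hydroxyl. Ring B should be spared because it is activated only by a diaryl ether oxygen shared with the electron-poor ring A and is deactivated by its own bromine, and because bromine is limited to three equivalents with the last two added cold after aromatization. The O/OAr/Br pattern at C1–C3 is carried in from the dione, so it does not depend on any aromatic substitution.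

**Compound list**

1 | cyclohexane-1,3-dione | O=C1CCCC(=O)C1 | starting material
2 | 2-diazocyclohexane-1,3-dione | [N-]=[N+]=C1C(=O)CCCC1=O | intermediate
3 | 2-bromophenol | Oc1ccccc1Br | starting material
4 | 2-(2-bromophenoxy)-3-hydroxycyclohex-2-en-1-one (enol form of 2-(2-bromophenoxy)cyclohexane-1,3-dione) | O=C1CCCC(O)=C1Oc1ccccc1Br | intermediate
5 | 3-bromo-2-(2-bromophenoxy)cyclohex-2-en-1-one | O=C1CCCC(Br)=C1Oc1ccccc1Br | intermediate
6 | 3,6-dibromo-2-(2-bromophenoxy)cyclohex-2-en-1-one (racemic, not isolated) | O=C1C(Br)CCC(Br)=C1Oc1ccccc1Br | intermediate
7 | 3-bromo-2-(2-bromophenoxy)phenol (not isolated) | Oc1cccc(Br)c1Oc1ccccc1Br | intermediate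
8 | 3,4,6-tribromo-2-(2-bromophenoxy)phenol | Oc1c(Br)cc(Br)c(Br)c1Oc1ccccc1Br | target

**Totals**

Total step count: 4
Longest linear sequence: 4 steps (1 → 2 → 4 → 5 → 8); 3 enters in step 2.

**Steps most likely to fail**

Step 4.
- Risk: dehydrobromination of the α-bromo enone may lag behind further bromination. Bromine and HBr would then stay together long enough to brominate ring B para to the ether oxygen or to spread bromine unevenly over the cyclohexenone, so the three-equivalent budget is spent in the wrong places.
- Fallback: setting out from 5, ring A would be aromatized without free bromine by CuBr2 (2.2 equiv, the divalent copper bromide) and LiBr in MeCN at reflux, a known cyclohexenone-to-phenol method, and phenol 7 would be isolated. Phenol 7 would then be dibrominated with N-bromosuccinimide (2.0 equiv) in MeCN at 0 °C, where the hydroxyl directs to C4 and C6 and the ether ring is left alone. This returns to the route at 8. No compound outside the list arises on this detour (F0).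

Step 2.
- Risk: the acceptor/acceptor carbenoid may be diverted from the hydroxyl group to aromatic substitution of the phenol, to the lone pairs of the aryl bromine, or to O–H insertion into the acidic enol of the product. Alternatively 2 may lose N2 only at temperatures where Wolff rearrangement competes.
- Fallback (ether first, ring second): the detour sets out from 3 and avoids any carbene. Commercial methyl 5-oxohexanoate (COC(=O)CCCC(C)=O) would be brominated at its methyl group with Br2 in MeOH at 0 °C to methyl 6-bromo-5-oxohexanoate F1. Williamson etherification of 3 with F1 (K2CO3, acetone, rt) would give methyl 6-(2-bromophenoxy)-5-oxohexanoate F2. Intramolecular Claisen condensation (KOtBu, THF, 0 °C → rt, acidic work-up), in which the aryloxy-substituted C6 enolate attacks the ester, would close the six-membered dione and return to the route at 4.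

Step 3.
- Risk: bromide may fail to displace the activated enol oxygen at the crowded, aryloxy-substituted enol carbon, or the HBr formed may return the vinylogous acyl bromide to 4 during isolation.
- Fallback: setting out from 4, the enol would first be isolated as its mesylate (MsCl, K2CO3, MeCN, rt), 2-(2-bromophenoxy)-3-oxocyclohex-1-en-1-yl methanesulfonate F3, a stable activated vinylogous ester. Treatment with Bu4NBr and BF3·OEt2 in CH2Cl2 would then exchange mesylate for bromide by Lewis-acid-assisted conjugate addition–elimination under non-protic conditions, returning to the route at 5.

**Further compounds**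

F0 | step 4 | none | none
F1 | step 2 | methyl 6-bromo-5-oxohexanoate | COC(=O)CCCC(=O)CBr
F2 | step 2 | methyl 6-(2-bromophenoxy)-5-oxohexanoate | COC(=O)CCCC(=O)COc1ccccc1Br
F3 | step 3 | 2-(2-bromophenoxy)-3-oxocyclohex-1-en-1-yl methanesulfonate | CS(=O)(=O)OC1=C(Oc2ccccc2Br)C(=O)CCC1
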